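**Strategy.** Clerodane numbering is used. The plan rests on cutting ring B at the C5–C10 ring-fusion bond and at C8–C9: the array C5(Me)–C10(H)–C9(Me)(CHO)–C8(Me)(OH) is the retron of a radical conjugate addition followed by an aldol addition. In one operation an acyclic dienyl enal ketone folds into the trans-decalin: hydrogen-atom transfer to C19 of a 2-substituted 1,3-diene gives a C5 radical that closes ring A on the enal carbon C10, and the enolate so formed closes ring B on the C8 methyl ketone, setting C5, C10, C9 and C8 and leaving the C3=C4 alkene in place. C6 and C7, the only stereocentres of the precursor, come from D-tartaric acid.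

Key step: step 8

Assumption: compounds 1, 5 and 15 are taken as purchasable; atoms carry clerodane numbers (ring A: C1–C5 and C10; ring B: C5–C10; C17 on C8, C18 on C4, C19 on C5, C20 on C9, C11–C16 side chain).

Step 1
Reactants: 1 dimethyl (4S,5S)-2,2-dimethyl-1,3-dioxolane-4,5-dicarboxylate
Product: 2 (4S,5S)-N4,N5-dimethoxy-N4,N5,2,2-tetramethyl-1,3-dioxolane-4,5-dicarboxamide
Conditions: MeNH(OMe)·HCl (3 equiv), i-PrMgCl (6 equiv), THF, −20 °C to 0 °C
Reagents that add atoms: N,O-dimethylhydroxylamine hydrochloride, CNOC.Cl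
Why: Aminolysis of both esters by the chloromagnesium amide (Weinreb amide formation) should proceed at low temperature without enolising the trans-dioxolane stereocentres.

Step 2
Reactants: 2 (4S,5S)-N4,N5-dimethoxy-N4,N5,2,2-tetramethyl-1,3-dioxolane-4,5-dicarboxamide
Product: 3 1,1'-[(4S,5S)-2,2-dimethyl-1,3-dioxolane-4,5-diyl]di(ethan-1-one)
Conditions: MeMgBr (2.5 equiv), THF, 0 °C
Reagents that add atoms: methylmagnesium bromide, C[Mg]Br
Why: Weinreb ketone synthesis, in which the chelated tetrahedral intermediates stop after one methyl addition per amide, should give the C2-symmetric diketone.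

Step 3
Reactants: 3 1,1'-[(4S,5S)-2,2-dimethyl-1,3-dioxolane-4,5-diyl]di(ethan-1-one)
Product: 4 1-[(4S,5S)-5-acetyl-2,2-dimethyl-1,3-dioxolan-4-yl]ethenyl trifluoromethanesulfonate
Conditions: KHMDS (1.0 equiv), PhNTf2 (1.05 equiv), THF, −78 °C
Reagents that add atoms: N-phenylbis(trifluoromethanesulfonimide), O=S(=O)(N(c1ccccc1)S(=O)(=O)C(F)(F)F)C(F)(F)F
Why: Kinetic enolisation at a methyl group and O-sulfonylation (enol triflate formation) should give mainly the mono-triflate with one equivalent of base, since the two ketones are equivalent by C2 symmetry and the hindered ring C–H is not removed.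

Step 4
Reactants: 5 5-methylhex-4-enal
Product: 6 (2Z)-2-iodo-7-methylocta-2,6-diene
Conditions: EtPPh3I, n-BuLi, THF, rt; I2, −78 °C; NaHMDS, −20 °C; then 5, −78 °C to rt
Reagents that add atoms: ethyltriphenylphosphonium iodide, CC[P+](c1ccccc1)(c1ccccc1)c1ccccc1.[I-]; iodine, [I][I]
Why: Stork–Zhao-type Wittig olefination with the α-iodo ylide should give the 2-iodoalk-2-ene with iodine cis to the chain (Z) under kinetic control.

Step 5
Reactants: 6 (2Z)-2-iodo-7-methylocta-2,6-diene
Product: 7 (2E,6Z)-7-iodo-2-methylocta-2,6-dien-1-ol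
Conditions: SeO2 (0.5 equiv), t-BuOOH (2 equiv), CH2Cl2, 0 °C to rt
Reagents that add atoms: selenium dioxide, O=[Se]=O; tert-butyl hydroperoxide, CC(C)(C)OO
Why: Selenium dioxide allylic oxidation (ene reaction then 2,3-shift) should select the (E)-methyl of the electron-rich prenyl alkene, the iodoalkene being too electron-poor to react.

Step 6
Reactants: 7 (2E,6Z)-7-iodo-2-methylocta-2,6-dien-1-ol; 4 1-[(4S,5S)-5-acetyl-2,2-dimethyl-1,3-dioxolan-4-yl]ethenyl trifluoromethanesulfonate
Product: 10 1-[(4S,5R)-5-[(3Z,7E)-9-hydroxy-3,8-dimethylnona-1,3,7-trien-2-yl]-2,2-dimethyl-1,3-dioxolan-4-yl]ethan-1-one, via dilithio alkoxide 8 (not isolated), via alkenylzinc chloride 9 (not isolated)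
Conditions: 7, t-BuLi (3.1 equiv), Et2O, −78 °C; ZnCl2 (1.5 equiv), THF, −78 °C to 0 °C; 4, Pd(PPh3)4 (5 mol%), rt
Reagents that add atoms: none
Why: Iodine–lithium exchange with retention, transmetalation to zinc and Negishi cross-coupling with the enol triflate should join C4 to C5 with the Z geometry intact, the methyl ketone being inert to the organozinc.

Step 7
Reactants: 10 1-[(4S,5R)-5-[(3Z,7E)-9-hydroxy-3,8-dimethylnona-1,3,7-trien-2-yl]-2,2-dimethyl-1,3-dioxolan-4-yl]ethan-1-one
Product: 11 (2E,6Z)-8-[(4R,5S)-5-acetyl-2,2-dimethyl-1,3-dioxolan-4-yl]-2,7-dimethylnona-2,6,8-trienal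
Conditions: MnO2 (20 equiv), CH2Cl2, rt
Reagents that add atoms: none
Why: Manganese dioxide oxidation of the primary allylic alcohol should give the (E)-enal without touching the diene or the ketone.

Step 8
Reactants: 11 (2E,6Z)-8-[(4R,5S)-5-acetyl-2,2-dimethyl-1,3-dioxolan-4-yl]-2,7-dimethylnona-2,6,8-trienal
Product: 13 (5R,6R,7S,8R,9R,10S)-8-hydroxy-6,7-(isopropylidenedioxy)-12,13,14,15,16-pentanorclerod-3-en-11-al, via ring-A iron enolate 12 (not isolated)
Conditions: Fe(acac)3 (0.3 equiv), PhSiH3 (2.5 equiv), EtOH/ethylene glycol 5:1 (0.02 M), argon, 0 °C to rt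
Reagents that add atoms: none
Why: Proposed new method: the iron hydride from Fe(acac)3 and PhSiH3 should transfer a hydrogen atom to the terminal CH2 (C19) of the diene, the allylic radical should add through C5 to the enal carbon C10, divalent iron should reduce the α-formyl radical to an iron enolate, and this enolate should add to the C8 ketone; the closest known reaction type is the iron-hydride-initiated Giese addition–aldol annulation (radical–polar crossover) of isolated 1,1-disubstituted alkenes with enals, and the new element is that the donor alkene is the terminus of a 1,3-diene, so that the tertiary radical is allylic and the C3=C4 double bond is left in ring A. Ring A closes by 6-exo-trig radical addition with the allyl unit inside the new ring (which needs the 3Z diene), ring B by a 6-(enolexo)-exo-trig aldol addition. C5 and C10 are set in a chair-like transition state with the bulky C6 on the outer (pseudo-equatorial) position of the radical and the enal chain equatorial, which gives C19 trans to H10. C9 is set by allylic strain in the enolate (C11 eclipses H10, so C20 turns axial and syn to C19), C8 by the chelated chair aldol transition state (hydroxyl axial and cis to the formyl group). The step needs hydrogen-atom transfer to the electron-rich diene terminus and not to the enal, and it needs addition to the C5 face that leaves O6 and O7 equatorial: the C6 stereocentre should steer this (H6 anti to the forming bond, C7 in the open sector between C4 and C10), and only this adduct can close ring B through a chair with the trans-dioxolane diequatorial.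

Step 9
Reactants: 13 (5R,6R,7S,8R,9R,10S)-8-hydroxy-6,7-(isopropylidenedioxy)-12,13,14,15,16-pentanorclerod-3-en-11-al
Product: 14 (5R,6R,7S,8R,9R,10S,11E)-6,7-(isopropylidenedioxy)-12-(4,4,5,5-tetramethyl-1,3,2-dioxaborolan-2-yl)-13,14,15,16-tetranorcleroda-3,11-dien-8-ol
Conditions: CrCl2 (8 equiv), Cl2CHBpin (2 equiv), LiI (4 equiv), THF, rt
Reagents that add atoms: 2-(dichloromethyl)-4,4,5,5-tetramethyl-1,3,2-dioxaborolane, ClC(Cl)B1OC(C)(C)C(C)(C)O1
Why: Takai–Utimoto-type olefination with the gem-dichromium boronate should convert the non-enolisable aldehyde into the (E)-alkenyl boronate under non-basic conditions that avoid retro-aldol cleavage of the β-hydroxy aldehyde.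

Step 10
Reactants: 14 (5R,6R,7S,8R,9R,10S,11E)-6,7-(isopropylidenedioxy)-12-(4,4,5,5-tetramethyl-1,3,2-dioxaborolan-2-yl)-13,14,15,16-tetranorcleroda-3,11-dien-8-ol; 15 4-bromofuran-2(5H)-one
Product: 16 (5R,6R,7S,8R,9R,10S,11E)-8-hydroxy-6,7-(isopropylidenedioxy)cleroda-3,11,13-trien-15,16-olide
Conditions: PdCl2(dppf) (5 mol%), K3PO4 (3 equiv), THF/H2O 10:1, rt
Reagents that add atoms: none
Why: Suzuki–Miyaura coupling of the alkenyl boronate with the vinylogous acyl bromide should proceed with retention and give the (11E)-dienyl butenolide under base mild enough for the lactone.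

Step 11
Reactants: 16 (5R,6R,7S,8R,9R,10S,11E)-8-hydroxy-6,7-(isopropylidenedioxy)cleroda-3,11,13-trien-15,16-olide
Product: 17 (5R,6R,7S,8R,9R,10S,11E)-6,7,8-trihydroxycleroda-3,11,13-trien-15,16-olide
Conditions: AcOH/H2O 4:1, 45 °C
Reagents that add atoms: none
Why: Acid hydrolysis of the strained trans-fused isopropylidene acetal should free the 6,7-diol while the tertiary alcohol, the trisubstituted alkene and the butenolide survive aqueous acetic acid.

Step 12
Reactants: 17 (5R,6R,7S,8R,9R,10S,11E)-6,7,8-trihydroxycleroda-3,11,13-trien-15,16-olide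
Product: 18 (5R,6R,7S,8R,9R,10S,11E)-6,7-diacetoxy-8-hydroxycleroda-3,11,13-trien-15,16-olide
Conditions: Ac2O (5 equiv), pyridine, DMAP (0.1 equiv), CH2Cl2, 0 °C to rt
Reagents that add atoms: acetic anhydride, CC(=O)OC(C)=O
Why: DMAP-catalysed acetylation should esterify the two secondary equatorial hydroxyls and leave the axial tertiary C8 hydroxyl, shielded by the quaternary C9, free.

**Compound list**

1 | dimethyl (4S,5S)-2,2-dimethyl-1,3-dioxolane-4,5-dicarboxylate (acetonide of dimethyl D-tartrate) | COC(=O)[C@H]1OC(C)(C)O[C@@H]1C(=O)OC | starting material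
2 | (4S,5S)-N4,N5-dimethoxy-N4,N5,2,2-tetramethyl-1,3-dioxolane-4,5-dicarboxamide | CON(C)C(=O)[C@H]1OC(C)(C)O[C@@H]1C(=O)N(C)OC | intermediate
3 | 1,1'-[(4S,5S)-2,2-dimethyl-1,3-dioxolane-4,5-diyl]di(ethan-1-one) | CC(=O)[C@H]1OC(C)(C)O[C@@H]1C(C)=O | intermediate
4 | 1-[(4S,5S)-5-acetyl-2,2-dimethyl-1,3-dioxolan-4-yl]ethenyl trifluoromethanesulfonate | CC(=O)[C@H]1OC(C)(C)O[C@@H]1C(=C)OS(=O)(=O)C(F)(F)F | intermediate
5 | 5-methylhex-4-enal | CC(C)=CCCC=O | starting material
6 | (2Z)-2-iodo-7-methylocta-2,6-diene | C/C(I)=C/CCC=C(C)C | intermediate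
7 | (2E,6Z)-7-iodo-2-methylocta-2,6-dien-1-ol | OC/C(C)=C/CC/C=C(/C)I | intermediate
8 | lithium (2E,6E)-7-lithio-2-methylocta-2,6-dien-1-olate | [Li]OC/C(C)=C/CC/C=C(/C)[Li] | intermediate
9 | chlorozinc (2Z,6E)-8-(lithiooxy)-7-methylocta-2,6-dien-2-yl species | [Li]OC/C(C)=C/CC/C=C(/C)[Zn]Cl | intermediate
10 | 1-[(4S,5R)-5-[(3Z,7E)-9-hydroxy-3,8-dimethylnona-1,3,7-trien-2-yl]-2,2-dimethyl-1,3-dioxolan-4-yl]ethan-1-one | CC(=O)[C@H]1OC(C)(C)O[C@@H]1C(=C)/C(C)=C\CC/C=C(\C)CO | intermediate
11 | (2E,6Z)-8-[(4R,5S)-5-acetyl-2,2-dimethyl-1,3-dioxolan-4-yl]-2,7-dimethylnona-2,6,8-trienal | CC(=O)[C@H]1OC(C)(C)O[C@@H]1C(=C)/C(C)=C\CC/C=C(\C)C=O | intermediate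
12 | ring-A iron enolate, drawn as the free enol: 1-[(4S,5R)-5-[(1R,6R)-6-(1-hydroxyprop-1-en-2-yl)-1,2-dimethylcyclohex-2-en-1-yl]-2,2-dimethyl-1,3-dioxolan-4-yl]ethan-1-one | CC(=O)[C@H]1OC(C)(C)O[C@@H]1[C@@]2(C)C(C)=CCC[C@@H]2C(C)=CO | intermediate
13 | (5R,6R,7S,8R,9R,10S)-8-hydroxy-6,7-(isopropylidenedioxy)-12,13,14,15,16-pentanorclerod-3-en-11-al | CC1(C)O[C@H]2[C@H](O1)[C@](C)(O)[C@](C)(C=O)[C@H]3CCC=C(C)[C@]23C | intermediate
14 | (5R,6R,7S,8R,9R,10S,11E)-6,7-(isopropylidenedioxy)-12-(4,4,5,5-tetramethyl-1,3,2-dioxaborolan-2-yl)-13,14,15,16-tetranorcleroda-3,11-dien-8-ol | CC1(C)O[C@H]2[C@H](O1)[C@](C)(O)[C@](C)(/C=C/B1OC(C)(C)C(C)(C)O1)[C@H]3CCC=C(C)[C@]23C | intermediate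
15 | 4-bromofuran-2(5H)-one | BrC1=CC(=O)OC1 | starting material
16 | (5R,6R,7S,8R,9R,10S,11E)-8-hydroxy-6,7-(isopropylidenedioxy)cleroda-3,11,13-trien-15,16-olide | CC1(C)O[C@H]2[C@H](O1)[C@](C)(O)[C@](C)(/C=C/C1=CC(=O)OC1)[C@H]3CCC=C(C)[C@]23C | intermediate
17 | (5R,6R,7S,8R,9R,10S,11E)-6,7,8-trihydroxycleroda-3,11,13-trien-15,16-olide | O[C@H]1[C@H](O)[C@](C)(O)[C@](C)(/C=C/C2=CC(=O)OC2)[C@H]2CCC=C(C)[C@]12C | intermediate
18 | (5R,6R,7S,8R,9R,10S,11E)-6,7-diacetoxy-8-hydroxycleroda-3,11,13-trien-15,16-olide | CC(=O)O[C@H]1[C@H](OC(C)=O)[C@](C)(O)[C@](C)(/C=C/C2=CC(=O)OC2)[C@H]2CCC=C(C)[C@]12C | target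

**Totals.** Total step count: 12. Longest linear sequence: 10 steps (steps 1, 2, 3, 6, 7, 8, 9, 10, 11, 12).

**Steps most likely to fail**

1. Step 8 (labelled step). Process at risk: the stabilised and hindered allylic radical may be reduced or may couple before it cyclises, and addition to C10 may take place on the wrong face of C5 relative to C6 — the simple steric model for a radical next to an alkoxy stereocentre (attack anti to the ring carbon C7) predicts the undesired face, so this selectivity is the least secure element of the route. The fallback uses known chemistry: the radical is kept out of conjugation and the C3=C4 alkene is made afterwards. It sets out from 4 and comes back at 14. Nozaki–Hiyama–Kishi coupling of 4 with commercial 6-methylhept-5-enal (CrCl2, catalytic NiCl2, DMF) should give the allylic alcohol F1 as both C4 epimers. SeO2/t-BuOOH should give the (E)-allylic diol F2, and TEMPO/PhI(OAc)2 the hydroxy enal F3. The established iron-hydride Giese addition–aldol annulation (Fe(acac)3, PhSiH3), now through a non-allylic tertiary radical, should give the 4-hydroxy decalin aldehyde F4. The chromium olefination of step 9 should give the alkenyl boronate F5, Dess–Martin oxidation the C4 ketone F6, and KHMDS/PhNTf2 the enol triflate F7 (only C3 can be enolised). Pd(PPh3)4/MeZnCl then installs C18 and returns 14.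

2. Step 9. Process at risk: slow addition of the bulky gem-dichromium reagent to the neopentyl aldehyde flanked by C19 and C20, with retro-aldol opening of ring B through the chromium alkoxide. The fallback builds the butenolide on the chain instead of coupling it; it sets out from 13 and comes back at 16. Masamune–Roush Horner–Wadsworth–Emmons olefination of 13 with dimethyl [3-(tert-butyldimethylsilyloxy)-2-oxopropyl]phosphonate (LiCl, i-Pr2NEt, MeCN) should give the (E)-silyloxy enone F8. HF·pyridine should give the hydroxy enone F9. Ph3P=C=C=O (toluene, 80 °C; O-acylation then intramolecular Wittig reaction) should close the butenolide and return 16.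

3. Step 6. Process at risk: incomplete iodine–lithium exchange or protonation of the alkenyl metal next to the alkoxide, and sluggish coupling of two hindered partners with homocoupling. The fallback replaces cross-coupling by carbonyl addition and olefination; it sets out from 2 and 8 (8 made from 7 as in step 6) and comes back at 10. Addition of 8 to an excess of 2 (THF, −78 °C) should give the enone amide F10. Wittig methylenation (Ph3P=CH2, THF, 0 °C) should give the dienyl amide F11. MeMgBr (THF, 0 °C) returns 10.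

Further compounds
F1 | step 8 | 1-[(4S,5R)-5-(3-hydroxy-8-methylnona-1,7-dien-2-yl)-2,2-dimethyl-1,3-dioxolan-4-yl]ethan-1-one (both carbinol epimers) | CC(=O)[C@H]1OC(C)(C)O[C@@H]1C(=C)C(O)CCCC=C(C)C
F2 | step 8 | 1-[(4S,5R)-5-[(7E)-3,9-dihydroxy-8-methylnona-1,7-dien-2-yl]-2,2-dimethyl-1,3-dioxolan-4-yl]ethan-1-one | CC(=O)[C@H]1OC(C)(C)O[C@@H]1C(=C)C(O)CCC/C=C(\C)CO
F3 | step 8 | (2E)-8-[(4R,5S)-5-acetyl-2,2-dimethyl-1,3-dioxolan-4-yl]-7-hydroxy-2-methylnona-2,8-dienal | CC(=O)[C@H]1OC(C)(C)O[C@@H]1C(=C)C(O)CCC/C=C(\C)C=O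
F4 | step 8 | 4,8-dihydroxy-6,7-(isopropylidenedioxy)-12,13,14,15,16,18-hexanorclerodan-11-al (C5 to C10 as in 13; C4 epimers) | CC1(C)O[C@H]2[C@H](O1)[C@](C)(O)[C@](C)(C=O)[C@H]3CCCC(O)[C@]23C
F5 | step 8 | (11E)-6,7-(isopropylidenedioxy)-12-(4,4,5,5-tetramethyl-1,3,2-dioxaborolan-2-yl)-13,14,15,16,18-pentanorclerod-11-ene-4,8-diol (C4 epimers) | CC1(C)O[C@H]2[C@H](O1)[C@](C)(O)[C@](C)(/C=C/B1OC(C)(C)C(C)(C)O1)[C@H]3CCCC(O)[C@]23C
F6 | step 8 | (11E)-8-hydroxy-6,7-(isopropylidenedioxy)-12-(4,4,5,5-tetramethyl-1,3,2-dioxaborolan-2-yl)-13,14,15,16,18-pentanorclerod-11-en-4-one | CC1(C)O[C@H]2[C@H](O1)[C@](C)(O)[C@](C)(/C=C/B1OC(C)(C)C(C)(C)O1)[C@H]3CCCC(=O)[C@]23C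
F7 | step 8 | (11E)-8-hydroxy-6,7-(isopropylidenedioxy)-12-(4,4,5,5-tetramethyl-1,3,2-dioxaborolan-2-yl)-13,14,15,16,18-pentanorcleroda-3,11-dien-4-yl trifluoromethanesulfonate | CC1(C)O[C@H]2[C@H](O1)[C@](C)(O)[C@](C)(/C=C/B1OC(C)(C)C(C)(C)O1)[C@H]3CCC=C(OS(=O)(=O)C(F)(F)F)[C@]23C
F8 | step 9 | (11E)-16-(tert-butyldimethylsilyloxy)-8-hydroxy-6,7-(isopropylidenedioxy)-14,15-dinorcleroda-3,11-dien-13-one | CC1(C)O[C@H]2[C@H](O1)[C@](C)(O)[C@](C)(/C=C/C(=O)CO[Si](C)(C)C(C)(C)C)[C@H]3CCC=C(C)[C@]23C
F9 | step 9 | (11E)-8,16-dihydroxy-6,7-(isopropylidenedioxy)-14,15-dinorcleroda-3,11-dien-13-one | CC1(C)O[C@H]2[C@H](O1)[C@](C)(O)[C@](C)(/C=C/C(=O)CO)[C@H]3CCC=C(C)[C@]23C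
F10 | step 6 | (4S,5S)-5-[(2Z,6E)-8-hydroxy-2,7-dimethylocta-2,6-dienoyl]-N-methoxy-N,2,2-trimethyl-1,3-dioxolane-4-carboxamide | CON(C)C(=O)[C@H]1OC(C)(C)O[C@@H]1C(=O)/C(C)=C\CC/C=C(\C)CO
F11 | step 6 | (4S,5R)-5-[(3Z,7E)-9-hydroxy-3,8-dimethylnona-1,3,7-trien-2-yl]-N-methoxy-N,2,2-trimethyl-1,3-dioxolane-4-carboxamide | CON(C)C(=O)[C@H]1OC(C)(C)O[C@@H]1C(=C)/C(C)=C\CC/C=C(\C)CO
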